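**Retrosynthetic overview**
- Ring A is bought whole: 3-methoxycatechol 1 is tribrominated to catechol 2, so every ring-A bromine is in place before the coupling.
- Ring B is bought whole: 2,4-dibromo-1-iodobenzene 3 and the dummy arene 1,3,5-trimethoxybenzene 4 give, via the Koser-type λ3-iodane 5, the aryl(TMP)iodonium tosylate 6. In 6 the normally nucleophilic C-1 of the bromoarene is an aryl cation equivalent.
- Key disconnection: the diaryl ether C–O bond. The oxygen of mono-phenoxide 7 (from 2) is joined to that reversed-polarity aryl carbon by ligand coupling in λ3-iodane 8. This is done last, on the unprotected catechol, and gives target 9 directly.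
- There is no C–C bond outside the two purchased benzene rings, so this C–O bond is the only strategic bond. No ring is formed at any stage.

Assumption: the SMILES has no stereocentre and the molecule is achiral, so "single enantiomer" needs no stereocontrol.

**Route**

Step 1
Reactants: 1 3-methoxycatechol (3-methoxybenzene-1,2-diol)
Product: 2 4,5,6-tribromo-3-methoxybenzene-1,2-diol
Conditions: Br2 (3.1 equiv), AcOH, 10 °C → rt, dark; aq. Na2S2O4 wash
Reagents that add atoms: bromine, BrBr
Why: each of the three free ring positions is ortho or para to an oxygen donor, so exhaustive electrophilic aromatic bromination fills all of them (as in catechol → tetrabromocatechol), and the dithionite wash returns any o-quinone to the catechol; no stereocentre.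

Step 2
Reactants: 3 2,4-dibromo-1-iodobenzene; 4 1,3,5-trimethoxybenzene
Product: 6 (2,4-dibromophenyl)(2,4,6-trimethoxyphenyl)iodonium 4-methylbenzenesulfonate, via hydroxy(tosyloxy)-λ3-iodane 5 (not isolated)
Conditions: mCPBA (1.1 equiv), TsOH·H2O (1.05 equiv), MeCN, 77 °C, 30 min; then 4 (1.05 equiv), 77 °C, 10 min; Et2O trituration
Reagents that add atoms: p-toluenesulfonic acid (used as monohydrate), Cc1ccc(cc1)S(=O)(=O)O (tosylate of 5 and 6); mCPBA, OOC(=O)c1cccc(Cl)c1 (oxygen of the I–OH in 5 only, lost as water on the way to 6)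
Why: mCPBA oxidises the aryl iodide to iodine(III), TsOH traps it as Koser-type 5, and the very electron-rich arene 4 then substitutes at iodine by SEAr (one-pot aryl(TMP)iodonium tosylate synthesis); no stereocentre.

Step 3
Reactants: 2 4,5,6-tribromo-3-methoxybenzene-1,2-diol; 6 (2,4-dibromophenyl)(2,4,6-trimethoxyphenyl)iodonium 4-methylbenzenesulfonate
Product: 9 3,4,5-tribromo-2-(2,4-dibromophenoxy)-6-methoxyphenol, via potassium monophenoxide 7 (not isolated), via aryloxy-λ3-iodane 8 (not isolated)
Conditions: t-BuOK (1.0 equiv), THF, 0 °C, 15 min; then 6 (1.0 equiv), THF–MeCN, 0 → 45 °C, Ar, dark; aq. NH4Cl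
Reagents that add atoms: potassium tert-butoxide, CC(C)(C)[O-].[K+] (K+ of 7 only; nothing from it remains in 9)
Why: Proposed new method: one equivalent of base should remove the more acidic O-1 proton (ortho- and para-bromine; anion held by an H-bond from the central OH), this oxygen replaces tosylate on iodine(III) to give T-shaped 8, and ligand coupling transfers the ortho-substituted, electron-poor 2,4-dibromophenyl group rather than the TMP dummy, so the bromoarene carbon reacts as an aryl cation; the closest known reaction is the metal-free O-arylation of phenols with aryl(TMP)iodonium salts, the site selectivity on a free catechol is the untested part, and no stereocentre is formed.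

**Compound list**

1 | 3-methoxycatechol (3-methoxybenzene-1,2-diol) | COc1cccc(O)c1O | starting material
2 | 4,5,6-tribromo-3-methoxybenzene-1,2-diol | COc1c(O)c(O)c(Br)c(Br)c1Br | intermediate
3 | 2,4-dibromo-1-iodobenzene | Ic1ccc(Br)cc1Br | starting material
4 | 1,3,5-trimethoxybenzene | COc1cc(OC)cc(OC)c1 | starting material
5 | 2,4-dibromo-1-[hydroxy(tosyloxy)-λ3-iodanyl]benzene | OI(OS(=O)(=O)c1ccc(C)cc1)c1ccc(Br)cc1Br | intermediate
6 | (2,4-dibromophenyl)(2,4,6-trimethoxyphenyl)iodonium 4-methylbenzenesulfonate | COc1cc(OC)c([I+]c2ccc(Br)cc2Br)c(OC)c1.Cc1ccc(cc1)S(=O)(=O)[O-] | intermediate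
7 | potassium 2,3,4-tribromo-6-hydroxy-5-methoxyphenolate | [K+].COc1c(O)c([O-])c(Br)c(Br)c1Br | intermediate
8 | (2,3,4-tribromo-6-hydroxy-5-methoxyphenoxy)(2,4-dibromophenyl)(2,4,6-trimethoxyphenyl)-λ3-iodane | COc1cc(OC)c(I(Oc2c(O)c(OC)c(Br)c(Br)c2Br)c2ccc(Br)cc2Br)c(OC)c1 | intermediate
9 | 3,4,5-tribromo-2-(2,4-dibromophenoxy)-6-methoxyphenol | COc1c(O)c(Oc2ccc(Br)cc2Br)c(Br)c(Br)c1Br | target

**Totals**

Total step count: 3. Longest linear sequence: 2 steps (1 → 2 → 9, or 3 → 6 → 9).

**Steps most likely to fail** (the route has three steps; all are listed, most risky first)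

Step 3. The risks are arylation at the central hydroxyl, a second arylation of 9, and oxidation of the catecholate by iodine(III). The fallback sets out from 6 and comes back at 9; it does not use 2. Commercial 2,3-dimethoxyphenol (COc1cccc(O)c1OC) has only the wanted hydroxyl free. It is deprotonated with t-BuOK in THF to potassium 2,3-dimethoxyphenolate F1 and arylated with 6 through (2,3-dimethoxyphenoxy)(2,4-dibromophenyl)(2,4,6-trimethoxyphenyl)-λ3-iodane F2, which gives 1-(2,4-dibromophenoxy)-2,3-dimethoxybenzene F3. BCl3 (1.1 equiv, CH2Cl2, −10 → 0 °C) cleaves only the central methyl ether, which is flanked on both sides and twisted out of the ring plane. This gives dichloro[2-(2,4-dibromophenoxy)-6-methoxyphenoxy]borane F4, and water hydrolyses it to 2-(2,4-dibromophenoxy)-6-methoxyphenol F5. Br2 (3.1 equiv, AcOH, rt → 40 °C) then fills the three free positions of the activated ring A, each para to an oxygen donor, while the dibromophenoxy ring is deactivated, and gives 9. The regiochemistry is fixed here by the building block and the chemoselective demethylation instead of by the acidity difference in 2.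

Step 1. The risks are oxidation of the electron-rich catechol to an o-quinone and a sluggish third bromination. The fallback sets out from 1 and comes back at 2. Compound 1 is protected with 2,2-dimethoxypropane (cat. TsOH, toluene, reflux) as 4-methoxy-2,2-dimethyl-1,3-benzodioxole F6, which cannot be oxidised to a quinone. NBS (3.3 equiv, DMF, rt → 60 °C) gives 5,6,7-tribromo-4-methoxy-2,2-dimethyl-1,3-benzodioxole F7. Aqueous TFA (or 6 M HCl, dioxane, 60 °C) removes the acetonide and gives 2.

Step 2. The risks are slow oxidation of the electron-poor, ortho-substituted aryl iodide, over-oxidation of 4, and a salt that will not crystallise. The fallback sets out from 3 and comes back at 9. Compound 3 is oxidised separately with sodium perborate tetrahydrate in AcOH (45 °C) to isolated 1-(diacetoxyiodo)-2,4-dibromobenzene F8. With commercial (2,4-dibromophenyl)boronic acid (OB(O)c1ccc(Br)cc1Br) and BF3·OEt2 (CH2Cl2, 0 °C; then aq. NaBF4), ipso-substitution at boron gives the symmetric salt bis(2,4-dibromophenyl)iodonium tetrafluoroborate F9, which needs no dummy ligand. F9 takes the place of 6 in step 3: with phenoxide 7 it forms (2,3,4-tribromo-6-hydroxy-5-methoxyphenoxy)bis(2,4-dibromophenyl)-λ3-iodane F10, which collapses to 9 and returns 3 for reuse.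

**Further compounds**

F1 | step 3 | potassium 2,3-dimethoxyphenolate | [K+].COc1cccc([O-])c1OC
F2 | step 3 | (2,3-dimethoxyphenoxy)(2,4-dibromophenyl)(2,4,6-trimethoxyphenyl)-λ3-iodane | COc1cc(OC)c(I(Oc2cccc(OC)c2OC)c2ccc(Br)cc2Br)c(OC)c1
F3 | step 3 | 1-(2,4-dibromophenoxy)-2,3-dimethoxybenzene | COc1cccc(Oc2ccc(Br)cc2Br)c1OC
F4 | step 3 | dichloro[2-(2,4-dibromophenoxy)-6-methoxyphenoxy]borane | COc1cccc(Oc2ccc(Br)cc2Br)c1OB(Cl)Cl
F5 | step 3 | 2-(2,4-dibromophenoxy)-6-methoxyphenol | COc1cccc(Oc2ccc(Br)cc2Br)c1O
F6 | step 1 | 4-methoxy-2,2-dimethyl-1,3-benzodioxole | COc1cccc2OC(C)(C)Oc12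
F7 | step 1 | 5,6,7-tribromo-4-methoxy-2,2-dimethyl-1,3-benzodioxole | COc1c(Br)c(Br)c(Br)c2OC(C)(C)Oc12
F8 | step 2 | 1-(diacetoxyiodo)-2,4-dibromobenzene | CC(=O)OI(OC(C)=O)c1ccc(Br)cc1Br
F9 | step 2 | bis(2,4-dibromophenyl)iodonium tetrafluoroborate | Brc1ccc([I+]c2ccc(Br)cc2Br)c(Br)c1.F[B-](F)(F)F
F10 | step 2 | (2,3,4-tribromo-6-hydroxy-5-methoxyphenoxy)bis(2,4-dibromophenyl)-λ3-iodane | COc1c(O)c(OI(c2ccc(Br)cc2Br)c2ccc(Br)cc2Br)c(Br)c(Br)c1Br
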